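Ring A (C1 bears OH, C2 the oxygen to ring B, C4 and C6 bromine) is opened at C4–C5. Both carbons are plain CH at the cyclohexenone stage, because the C4 bromine can be added after aromatisation, so this bond can be formed as an alkene by ring-closing metathesis. In one operation the metathesis converts an acyclic allyl homoallyl ketone into the six-membered carbocycle. The ketone is the latent C1 hydroxyl, and the ring B oxygen already sits on sp3 C2, placed there by SN2 alkylation of 2,4-dibromophenol, which makes an Ullmann-type ether coupling unnecessary. The precursor is racemic 5-(2,4-dibromophenoxy)octa-1,7-dien-4-one.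

Key step: step 4

Assumption: ring A is numbered as in the target (C1 = C–OH, C2 = C–O–ring B, C4 and C6 = C–Br); the target is achiral, so every intermediate with a stereocenter at the aryloxy-bearing carbon is made and used as the racemate.

Step 1
Reactants: 1 2,4-dibromophenol; 2 2-chloro-N-methoxy-N-methylacetamide
Product: 3 2-(2,4-dibromophenoxy)-N-methoxy-N-methylacetamide
Conditions: K2CO3, KI (cat.), acetone, reflux
Reagents that add atoms: none
Why: Williamson ether synthesis, in which the phenoxide of 1 displaces chloride from the primary α-carbon of 2 by SN2 (helped by halide exchange with KI), while the aryl bromides and the N-methoxy-N-methylamide are inert to carbonate.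

Step 2
Reactants: 3 2-(2,4-dibromophenoxy)-N-methoxy-N-methylacetamide; 4 allyl bromide
Product: 6 racemic 2-(2,4-dibromophenoxy)-N-methoxy-N-methylpent-4-enamide, via lithium enolate 5 (not isolated)
Conditions: LiN(SiMe3)2 (1.1 equiv), THF, −78 °C; then allyl bromide, −78 to −30 °C
Reagents that add atoms: none
Why: Enolate alkylation, in which the α-CH2 of 3 (acidified by the amide and the aryloxy group) is deprotonated by the non-nucleophilic silylamide without attack on the aryl bromides and the enolate 5 is C-allylated by SN2 on allyl bromide; the new stereocenter should form as a racemate, which suffices because this carbon becomes aromatic C2.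

Step 3
Reactants: 6 racemic 2-(2,4-dibromophenoxy)-N-methoxy-N-methylpent-4-enamide; 7 allylmagnesium bromide (CH2=CHCH2MgBr, solution in Et2O)
Product: 9 racemic 5-(2,4-dibromophenoxy)octa-1,7-dien-4-one, via magnesium chelate 8 (not isolated)
Conditions: THF/Et2O, −78 °C; then 1 M HCl, 0 °C
Reagents that add atoms: none
Why: Weinreb ketone synthesis, in which the allyl Grignard reagent adds once, the magnesium chelate 8 holds the tetrahedral adduct until the cold acidic quench so that no tertiary alcohol can form, and the non-basic work-up should release the β,γ-unsaturated ketone without moving the double bond into conjugation.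

Step 4
Reactants: 9 racemic 5-(2,4-dibromophenoxy)octa-1,7-dien-4-one
Product: 10 racemic 6-(2,4-dibromophenoxy)cyclohex-3-en-1-one
Conditions: second-generation Grubbs catalyst RuCl2(=CHPh)(H2IMes)(PCy3) (3 mol %), 1,4-benzoquinone (10 mol %), CH2Cl2 (0.01 M), 40 °C
Reagents that add atoms: none
Why: Olefin metathesis by the Chauvin mechanism: the ruthenium benzylidene loses PCy3 and exchanges with one terminal alkene of 9 to give a ruthenium alkylidene, and intramolecular [2+2] cycloaddition with the second alkene followed by cycloreversion of the ruthenacyclobutane forms the C4=C5 double bond of ring A and expels ethylene. The closest known reaction type is ring-closing metathesis of octa-1,7-dien-4-ones to cyclohex-3-en-1-ones. Ring A closes as a six-membered carbocycle by joining the two internal alkene carbons, a favoured ring size for this reaction, and the loss of volatile ethylene makes the closure irreversible. No stereocenter is created; the racemic aryloxy-bearing carbon (future C2) is a spectator and becomes sp2 in step 5. The step needs cyclisation to beat acyclic diene oligomerisation and migration of the allyl ketone double bond into conjugation; high dilution, two unhindered monosubstituted alkenes, a neutral medium and 1,4-benzoquinone as a scavenger of ruthenium hydrides should secure this. The aryl bromides, the ketone and the aryl ether are not expected to react with the catalyst.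

Step 5
Reactants: 10 racemic 6-(2,4-dibromophenoxy)cyclohex-3-en-1-one
Product: 13 2-(2,4-dibromophenoxy)phenol, via trans-4,5-dibromoketone 11 (not isolated), via 4-bromocyclohexenone 12 (not isolated)
Conditions: Br2 (1.05 equiv), CH2Cl2, −78 °C; then DBU (3 equiv), −78 °C to rt
Reagents that add atoms: none
Why: Bromination–dehydrobromination aromatisation, in which Br2 adds anti to the isolated C4=C5 alkene, DBU removes the β-bromide at C5 by E1cB elimination through the C6 enolate and then the remaining allylic C4 bromide by E2 elimination, and the resulting cyclohexa-2,4-dienone tautomerises to the phenol, so the bromine introduced here leaves again as hydrobromide.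

Step 6
Reactants: 13 2-(2,4-dibromophenoxy)phenol
Product: 15 2,4-dibromo-6-(2,4-dibromophenoxy)phenol (target), via monobromophenol 14 (not isolated)
Conditions: Br2 (2.1 equiv), AcOH, rt; aq Na2S2O3 work-up
Reagents that add atoms: bromine, BrBr
Why: Electrophilic aromatic bromination, in which the free C1 hydroxyl is the strongest activating group and should direct bromine first para (C4, giving 14) and then to the only free ortho position (C6), while ring B, deactivated by its two bromines, should stay untouched.

Compound list
1 | 2,4-dibromophenol | Oc1ccc(Br)cc1Br | starting material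
2 | 2-chloro-N-methoxy-N-methylacetamide | CON(C)C(=O)CCl | starting material
3 | 2-(2,4-dibromophenoxy)-N-methoxy-N-methylacetamide | CON(C)C(=O)COc1ccc(Br)cc1Br | intermediate
4 | allyl bromide (3-bromoprop-1-ene) | C=CCBr | starting material
5 | lithium (Z)-2-(2,4-dibromophenoxy)-1-[methoxy(methyl)amino]ethen-1-olate | [Li]O/C(=C\Oc1ccc(Br)cc1Br)N(C)OC | intermediate (not isolated)
6 | racemic 2-(2,4-dibromophenoxy)-N-methoxy-N-methylpent-4-enamide | CON(C)C(=O)C(CC=C)Oc1ccc(Br)cc1Br | intermediate
7 | allylmagnesium bromide | C=CC[Mg]Br | starting material
8 | bromomagnesium 5-(2,4-dibromophenoxy)-4-[methoxy(methyl)amino]octa-1,7-dien-4-olate (mixture of diastereomers) | C=CCC(O[Mg]Br)(N(C)OC)C(CC=C)Oc1ccc(Br)cc1Br | intermediate (not isolated)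
9 | racemic 5-(2,4-dibromophenoxy)octa-1,7-dien-4-one | C=CCC(=O)C(CC=C)Oc1ccc(Br)cc1Br | intermediate
10 | racemic 6-(2,4-dibromophenoxy)cyclohex-3-en-1-one | O=C1CC=CCC1Oc1ccc(Br)cc1Br | intermediate
11 | trans-4,5-dibromo-2-(2,4-dibromophenoxy)cyclohexan-1-one (racemic, both C2 epimers; one enantiomer drawn) | O=C1C[C@H](Br)[C@@H](Br)CC1Oc1ccc(Br)cc1Br | intermediate (not isolated)
12 | 4-bromo-6-(2,4-dibromophenoxy)cyclohex-2-en-1-one (racemic, mixture of diastereomers) | O=C1C=CC(Br)CC1Oc1ccc(Br)cc1Br | intermediate (not isolated)
13 | 2-(2,4-dibromophenoxy)phenol | Oc1ccccc1Oc1ccc(Br)cc1Br | intermediate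
14 | 4-bromo-2-(2,4-dibromophenoxy)phenol | Oc1ccc(Br)cc1Oc1ccc(Br)cc1Br | intermediate (not isolated)
15 | 2,4-dibromo-6-(2,4-dibromophenoxy)phenol | Oc1c(Br)cc(Br)cc1Oc1ccc(Br)cc1Br | target

Total step count: 6 steps.
Longest linear sequence: 6 steps (from 1 to 15).

Steps most likely to fail

Step 4. The ring closure may lose to intermolecular metathesis (oligomer formation), or the allyl ketone double bond may migrate into conjugation before cyclisation, leaving an internal, electron-poor alkene that closes poorly. The fallback removes the ketone for the metathesis and keeps the same C4–C5 bond formation. It sets out from 9, which is reduced with NaBH4/CeCl3 in MeOH at −40 °C to 5-(2,4-dibromophenoxy)octa-1,7-dien-4-ol F1. This homoallylic alcohol cannot isomerise to an enone and should cyclise with RuCl2(=CHPh)(H2IMes)(PCy3) in dilute CH2Cl2 at 40 °C to 6-(2,4-dibromophenoxy)cyclohex-3-en-1-ol F2. Oxidation of F2 with Dess–Martin periodinane buffered with NaHCO3 in CH2Cl2 should return the route to 10 without shifting the alkene.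

Step 2. The strong base may fragment the N-methoxy amide (loss of formaldehyde to leave the N-methyl amide), or a second allylation may compete with the first. The fallback carries out the allylation on an ester enolate and installs the N-methoxy-N-methylamide afterwards. It sets out from 1, which is alkylated with ethyl bromoacetate (K2CO3, acetone, reflux) to ethyl 2-(2,4-dibromophenoxy)acetate F3. Deprotonation with LiN(SiMe3)2 in THF at −78 °C and alkylation with allyl bromide 4 should give racemic ethyl 2-(2,4-dibromophenoxy)pent-4-enoate F4. Aminolysis of F4 with MeNH(OMe)·HCl/AlMe3 in CH2Cl2 (0 °C to rt) comes back to the route at 6.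

Step 5. The second loss of hydrobromide may stall at the allylic bromide, or enolisation may divert bromine to the carbon next to the ketone instead of the alkene. The fallback replaces addition–elimination by dehydrogenation. It sets out from 10, which is silylated with Me3SiOTf/Et3N in CH2Cl2 at 0 °C to {[6-(2,4-dibromophenoxy)cyclohexa-1,3-dien-1-yl]oxy}trimethylsilane F5 (the 1,4-diene regioisomer would behave alike). Dehydrogenation of F5 with DDQ in CH2Cl2 at rt should give [2-(2,4-dibromophenoxy)phenoxy]trimethylsilane F6, and cleavage of the silyl ether with dilute HCl in THF/water comes back to the route at 13.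

Further compounds
F1 | step 4 | 5-(2,4-dibromophenoxy)octa-1,7-dien-4-ol (racemic, both diastereomers) | C=CCC(O)C(CC=C)Oc1ccc(Br)cc1Br
F2 | step 4 | 6-(2,4-dibromophenoxy)cyclohex-3-en-1-ol (racemic, cis and trans) | OC1CC=CCC1Oc1ccc(Br)cc1Br
F3 | step 2 | ethyl 2-(2,4-dibromophenoxy)acetate | CCOC(=O)COc1ccc(Br)cc1Br
F4 | step 2 | racemic ethyl 2-(2,4-dibromophenoxy)pent-4-enoate | CCOC(=O)C(CC=C)Oc1ccc(Br)cc1Br
F5 | step 5 | {[6-(2,4-dibromophenoxy)cyclohexa-1,3-dien-1-yl]oxy}trimethylsilane (racemic) | C[Si](C)(C)OC1=CC=CCC1Oc1ccc(Br)cc1Br
F6 | step 5 | [2-(2,4-dibromophenoxy)phenoxy]trimethylsilane | C[Si](C)(C)Oc1ccccc1Oc1ccc(Br)cc1Br
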